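The dihydropyran ring (cyclopenta[c]pyran numbering: O2, C1, C7a, C4a, C4, C3) is disconnected at O2–C3 and C4–C4a. The key step exploits that O2–C1–C7a–C4a is the 1-oxadiene of a cyclopentenecarbaldehyde and that C3=C4, carrying the acyl and methyl groups, is a polarised ynone. A nickel(0)-catalysed formal [4+2] cycloaddition of (S)-5-methylcyclopent-1-enecarbaldehyde with an (R)-α-silyloxy propynyl ketone makes both bonds and the C4a stereocentre in one operation. It delivers the complete C15 terpenoid part as a 4H-pyran. The extra C1=C7a enol ether then serves the end game: protonation and C-alkylation of 4-hydroxy-5-methylcoumarin set C7a and C1 under thermodynamic control.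

Key step: step 6

Assumption: cyclopenta[c]pyran locants are used throughout (C1 bears the coumarin, C3 the acyl group, C4 and C7 the methyl groups). The target is read as (1R,4aS,7S,7aR) with an (R)-carbinol carbon. The phosphine ligands of 8 and the triflate counter-ion of 12 are left out of the SMILES.

Step 1
Reactants: 1 (S)-citronellal
Product: 2 (S)-3,7-dimethyl-2-methylideneoct-6-enal
Conditions: 37% aq. CH2O, pyrrolidine (10 mol%), propionic acid (10 mol%), i-PrOH, 45 °C
Reagents that add atoms: formaldehyde, C=O
Why: Organocatalytic α-methylenation (Mannich condensation, then loss of the amine) acts only at the CH2 next to the formyl group, and the neighbouring methyl-bearing stereocentre is not acidified and is carried through.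

Step 2
Reactants: 2 (S)-3,7-dimethyl-2-methylideneoct-6-enal
Product: 3 (S)-5-methylcyclopent-1-ene-1-carbaldehyde
Conditions: Grubbs II (2 mol%), CH2Cl2 (0.02 M), 40 °C
Reagents that add atoms: none
Why: Ring-closing metathesis between the 1,1-disubstituted enal alkene and the prenyl alkene closes the cyclopentene with unambiguous regiochemistry and is driven by loss of a volatile alkene; the stereocentre is untouched and becomes C7 (S).

Step 3
Reactants: 4 (R)-2-hydroxy-3-methylbutanoic acid
Product: 5 (R)-2-hydroxy-N-methoxy-N,3-dimethylbutanamide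
Conditions: MeNH(OMe)·HCl, EDC·HCl, HOBt (cat.), N-methylmorpholine, CH2Cl2, 0 °C to rt
Reagents that add atoms: N,O-dimethylhydroxylamine hydrochloride, CNOC.Cl
Why: In this carbodiimide amide coupling the hindered secondary hydroxyl group competes poorly with the amine, and the α-hydroxy acid stereocentre should not racemise.

Step 4
Reactants: 5 (R)-2-hydroxy-N-methoxy-N,3-dimethylbutanamide
Product: 6 (R)-N-methoxy-N,3-dimethyl-2-(triethylsilyloxy)butanamide
Conditions: TESCl, imidazole, CH2Cl2, 0 °C to rt
Reagents that add atoms: chlorotriethylsilane, CC[Si](Cl)(CC)CC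
Why: The TES ether from this standard silylation prevents cyclisation of the hydroxyl group onto the later ynone and protonolysis of organonickel species, yet is removable under mild fluoride conditions at the end.

Step 5
Reactants: 6 (R)-N-methoxy-N,3-dimethyl-2-(triethylsilyloxy)butanamide
Product: 7 (R)-2-methyl-3-(triethylsilyloxy)hept-5-yn-4-one
Conditions: 1-propynylmagnesium bromide (0.5 M in THF), THF, −20 to 0 °C; inverse quench into cold 1 M HCl
Reagents that add atoms: 1-propynylmagnesium bromide, CC#C[Mg]Br
Why: In the Weinreb ketone synthesis the N-methoxy-N-methyl amide stops the alkynyl Grignard addition at the ketone stage, and the cold acidic quench keeps the liberated amine protonated so that it cannot add to the ynone.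

Step 6
Reactants: 3 (S)-5-methylcyclopent-1-ene-1-carbaldehyde; 7 (R)-2-methyl-3-(triethylsilyloxy)hept-5-yn-4-one
Product: 9 (2R)-1-[(4aS,7S)-4,7-dimethyl-4a,5,6,7-tetrahydrocyclopenta[c]pyran-3-yl]-3-methyl-2-(triethylsilyloxy)butan-1-one, via oxanickelacycle 8 (not isolated)
Conditions: Ni(cod)2 (10 mol%), PCy3 (20 mol%), 3 (2 equiv), toluene, 80 °C, 7 added by syringe pump
Reagents that add atoms: none
Why: Proposed new method: Ni(0) binds the s-cis enal 3 and the ynone 7 and couples them oxidatively, joining the enal β-carbon C4a to the methyl-bearing β-carbon of the ynone (C4) to give the seven-membered O-bound enolate nickelacycle 8, and C(sp2)–O reductive elimination from 8 then joins O2 to C3 and returns Ni(0). The closest known reaction types are the nickel(0)/phosphine-catalysed [4+2] cycloaddition of 2-acylacrylate-type enones with alkynes to 4H-pyrans and the nickel-catalysed reductive couplings of enals with alkynes, which rest on the same oxidative cyclisation; a plain enal as oxadiene and an ynone as 2π partner go beyond both. The one ring that is closed, the six-membered pyran, arises by contraction of the seven-membered metallacycle, a stepwise formal hetero-Diels–Alder closure in which no endo/exo question arises because the 2π partner is an alkyne. The one new stereocentre, C4a, is controlled by the C7 methyl group next to the oxadiene: nickel and the alkyne should take the enal face anti to it, which puts C4 trans to that methyl group (4aS). The step needs regioselectivity, which the polarised ynone secures (C–C bond at its electrophilic β-carbon, nickel at the acyl-stabilised α-carbon, whose electron-poor alkenyl ligand should also ease the C–O elimination). It also needs cross-coupling over homo-coupling, for which 3 is used in excess and 7 is added slowly, while the neutral aprotic medium spares the silyl ether and the α-silyloxy ketone stereocentre.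

Step 7
Reactants: 10 1-(2-hydroxy-6-methylphenyl)ethan-1-one
Product: 11 4-hydroxy-5-methylcoumarin (4-hydroxy-5-methyl-2H-chromen-2-one)
Conditions: NaH (3 equiv), (EtO)2CO, toluene, 110 °C; then 2 M HCl
Reagents that add atoms: diethyl carbonate, CCOC(=O)OCC
Why: Claisen-type C-acylation of the methyl ketone enolate by diethyl carbonate followed by lactonisation onto the phenoxide is the standard 4-hydroxycoumarin synthesis from 2-hydroxyacetophenones, and the 6-methyl group of 10 becomes the 5-methyl group.

Step 8
Reactants: 9 (2R)-1-[(4aS,7S)-4,7-dimethyl-4a,5,6,7-tetrahydrocyclopenta[c]pyran-3-yl]-3-methyl-2-(triethylsilyloxy)butan-1-one; 11 4-hydroxy-5-methylcoumarin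
Product: 14 3-{(1R,4aS,7S,7aR)-3-[(2R)-2-hydroxy-3-methylbutanoyl]-4,7-dimethyl-1,4a,5,6,7,7a-hexahydrocyclopenta[c]pyran-1-yl}-4-hydroxy-5-methyl-2H-chromen-2-one (target), via oxocarbenium ion 12 (not isolated), via silyl ether 13 (not isolated)
Conditions: 11 (1.0 equiv), TfOH (10 mol%), MeCN, PFA flask, 0 °C to rt; then 48% aq. HF, same flask, 0 °C to rt
Reagents that add atoms: none
Why: This is an acid-catalysed Friedel–Crafts-type C-alkylation of a cyclic 1,3-dicarbonyl nucleophile by an enol-ether-derived oxocarbenium ion: only the electron-rich C1=C7a enol ether is protonated (C3=C4 is deactivated by the acyl group), reversible protonation should give the more stable cis-fused ion 12 (H7a syn to H4a, C1 trans to the C7 methyl group, 7aR), coumarin C3 attacks C1 from the convex face syn to H7a (1R), reversible ionisation of the C1–O2 bond lets O-alkylated or C1-epimeric material funnel into this most stable isomer 13, and HF then cleaves the TES ether.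

Compound list
1 | (S)-citronellal | O=CC[C@@H](C)CCC=C(C)C | starting material
2 | (S)-3,7-dimethyl-2-methylideneoct-6-enal | C=C(C=O)[C@@H](C)CCC=C(C)C | intermediate
3 | (S)-5-methylcyclopent-1-ene-1-carbaldehyde | O=CC1=CCC[C@@H]1C | intermediate
4 | (R)-2-hydroxy-3-methylbutanoic acid | OC(=O)[C@H](O)C(C)C | starting material
5 | (R)-2-hydroxy-N-methoxy-N,3-dimethylbutanamide | CON(C)C(=O)[C@H](O)C(C)C | intermediate
6 | (R)-N-methoxy-N,3-dimethyl-2-(triethylsilyloxy)butanamide | CON(C)C(=O)[C@H](O[Si](CC)(CC)CC)C(C)C | intermediate
7 | (R)-2-methyl-3-(triethylsilyloxy)hept-5-yn-4-one | CC#CC(=O)[C@H](O[Si](CC)(CC)CC)C(C)C | intermediate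
8 | seven-membered oxanickelacycle (Ni bound to O2 and C3, C4–C4a already formed, phosphines omitted) | CC1=C(C(=O)[C@H](O[Si](CC)(CC)CC)C(C)C)[Ni]OC=C2[C@@H]1CC[C@@H]2C | intermediate
9 | (2R)-1-[(4aS,7S)-4,7-dimethyl-4a,5,6,7-tetrahydrocyclopenta[c]pyran-3-yl]-3-methyl-2-(triethylsilyloxy)butan-1-one | CC1=C(C(=O)[C@H](O[Si](CC)(CC)CC)C(C)C)OC=C2[C@@H]1CC[C@@H]2C | intermediate
10 | 1-(2-hydroxy-6-methylphenyl)ethan-1-one | CC(=O)c1c(C)cccc1O | starting material
11 | 4-hydroxy-5-methylcoumarin | Cc1cccc2oc(=O)cc(O)c12 | intermediate
12 | cis-fused C1 oxocarbenium ion from C7a protonation of 9 (counter-ion omitted) | CC1=C(C(=O)[C@H](O[Si](CC)(CC)CC)C(C)C)[O+]=C[C@H]2[C@@H]1CC[C@@H]2C | intermediate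
13 | O-triethylsilyl ether of the target, (1R,4aS,7S,7aR), side chain (R) | CC1=C(C(=O)[C@H](O[Si](CC)(CC)CC)C(C)C)O[C@@H](c2c(O)c3c(C)cccc3oc2=O)[C@H]2[C@@H]1CC[C@@H]2C | intermediate
14 | 3-{(1R,4aS,7S,7aR)-3-[(2R)-2-hydroxy-3-methylbutanoyl]-4,7-dimethyl-1,4a,5,6,7,7a-hexahydrocyclopenta[c]pyran-1-yl}-4-hydroxy-5-methyl-2H-chromen-2-one | CC1=C(C(=O)[C@H](O)C(C)C)O[C@@H](c2c(O)c3c(C)cccc3oc2=O)[C@H]2[C@@H]1CC[C@@H]2C | target

Total step count: 8. Longest linear sequence: 5 steps (steps 3, 4, 5, 6, 8).

Steps most likely to fail

1. Step 6 (Proposed new method).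
- Risk: the cross oxidative cyclisation may be outrun by cyclotrimerisation of the ynone, by insertion of a second alkyne, or by 1,2-coupling at the formyl group. The C–O reductive elimination may be too slow, and facial selectivity at C4a may be incomplete.
- Fallback (known chemistry): it sets out from 6 and 3 and comes back at 9. (Z)-1-Ethoxyprop-1-ene is lithiated at C1 (t-BuLi, THF, −78 to 0 °C) and acylated with 6 to give the captodative enol ether (2Z,5R)-3-ethoxy-6-methyl-5-(triethylsilyloxy)hept-2-en-4-one F1. An inverse-electron-demand hetero-Diels–Alder reaction of F1 with 3 as the 1-oxadiene (Yb(fod)3 cat., neat, 80–110 °C, or high pressure) should join O2 to the ethoxy-bearing C3 and C4a to C4 in one operation. This gives the 3-ethoxy-3-acyl-3,4-dihydro cycloadduct F2, whose C3 and C4 configurations are of no consequence. PPTS in warm toluene then eliminates the alcohol across C3–C4 to give 9.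

2. Step 8.
- Risk: renewed ionisation of the fresh C1–O2 bond followed by capture of a second coumarin unit, hydrolytic ring opening, incomplete equilibration at C1 and C7a, or acid-induced epimerisation next to the ketone.
- Fallback: it sets out from 9 and comes back at 13. Mild hydration of the C1=C7a enol ether (oxalic acid, wet THF) gives the C1 lactol F3. Ethylenediammonium diacetate-catalysed Knoevenagel condensation of its open aldehyde form with 11 gives the 3-alkylidenechromane-2,4-dione F4. The diketone enol oxygen of F4 adds back to C1 by intramolecular oxa-Michael addition under thermodynamic control to give 13. Desilylation follows as in step 8.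

3. Step 5.
- Risk: conjugate addition of the liberated hydroxylamine to the ynone during the quench, and base-induced epimerisation of the α-silyloxy centre.
- Fallback: it sets out from 6 and comes back at 7. DIBAL-H (THF, −78 °C) reduces 6 to (R)-3-methyl-2-(triethylsilyloxy)butanal F5. Addition of 1-propynylmagnesium bromide gives (3R)-2-methyl-3-(triethylsilyloxy)hept-5-yn-4-ol F6 as a carbinol epimer mixture of no consequence. Dess–Martin or MnO2 oxidation gives 7 with no nucleophilic amine present.

Further compounds
F1 | step 6 | (2Z,5R)-3-ethoxy-6-methyl-5-(triethylsilyloxy)hept-2-en-4-one | C/C=C(\OCC)C(=O)[C@H](O[Si](CC)(CC)CC)C(C)C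
F2 | step 6 | 3-ethoxy-3,4-dihydro cycloadduct of F1 and 3 (C4a, C7 and side chain as in 9, mixture at C3 and C4) | CC1C(OCC)(C(=O)[C@H](O[Si](CC)(CC)CC)C(C)C)OC=C2[C@@H]1CC[C@@H]2C
F3 | step 8 | C1 lactol from hydration of 9 (cis-fused, anomer mixture) | CC1=C(C(=O)[C@H](O[Si](CC)(CC)CC)C(C)C)OC(O)[C@H]2[C@@H]1CC[C@@H]2C
F4 | step 8 | 3-alkylidene-5-methylchromane-2,4-dione from the open form of F3 and 11 (mixture at the methyl-bearing carbon next to the diketone) | CC(C(=O)C(=O)[C@H](O[Si](CC)(CC)CC)C(C)C)[C@H]1CC[C@H](C)[C@H]1C=C1C(=O)Oc2cccc(C)c2C1=O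
F5 | step 5 | (R)-3-methyl-2-(triethylsilyloxy)butanal | O=C[C@H](O[Si](CC)(CC)CC)C(C)C
F6 | step 5 | (3R)-2-methyl-3-(triethylsilyloxy)hept-5-yn-4-ol (epimer mixture at C4) | CC#CC(O)[C@H](O[Si](CC)(CC)CC)C(C)C
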